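**Remark on the chemistry:** ring B is numbered throughout as C1 (carbonyl-bearing), C2 (OH), C3 (H), C4 (CH3), C5 (OCH3), C6 (CH2OAc). Systematic names of intermediates use their own locants. All compounds of the main route are achiral.

## The problem

Preacredinone A (13) is an achiral benzophenone. Ring A is a 2,6-dimethoxyphenyl group and ring B is pentasubstituted, with only C3 still carrying hydrogen. There is no stereocentre, so the task is regiochemical and steric. Five different groups must be placed around ring B without ambiguity. The carbonyl carbon must then be joined to two aryl carbons that each have two ortho substituents. A carbonyl of this kind resists the usual constructions: a di-ortho-substituted aryl metal adds poorly to a di-ortho-substituted acyl electrophile, and Friedel–Crafts acylation of ring B has no reason to choose C1 over C3. The primary benzylic acetate will not survive hydride, organolithium reagents or aqueous base, and its ortho methoxy group makes the benzylic C–O bond prone to ionisation in strong acid. Once the acetate is lost, the free CH2OH can close onto the ketone as a five-membered hemiketal. Ring B is also a hydroquinone monoether and is easily oxidised to a quinone once the phenol is free. The feature that opens the route is that C1 is flanked by the C2 oxygen and the C6 CH2O group. This crowding slows direct aryl–aryl coupling at palladium but not the insertion of CO. The same two oxygen functions make C1–H the only ring hydrogen lying between two lithium-coordinating groups, so a halogen can be placed there with certainty.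

## Retrosynthesis

**13 ⇒ 12.** The last bond cut is the acetal C–O bond of a methoxymethyl (MOM) ether on the C2 phenol. The phenol has to be masked during the coupling, because a free ortho-iodophenol would capture an aroylpalladium intermediate as an ester. The same acetal is needed earlier as a directing group. Carrying the acetate through the coupling, instead of a second MOM group, reduces the end game to one acid step and avoids having to tell a primary alcohol from a phenol at the end. The forward reaction must cleave an aryl MOM ether, helped by the ortho carbonyl group, without touching the primary acetate.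

**12 ⇒ 9 + 10 + 11.** Both aryl–C(=O) bonds are cut at once. This leads to ring B iodide 9, 2,6-dimethoxyphenylboronic acid (10) and carbon monoxide (11). Cutting only one bond would require a hindered aryl anion to attack a hindered acyl group, or an aldehyde followed by an oxidation. The three-component cut brings the carbonyl in as CO, a small molecule that inserts into the crowded aryl–palladium bond and moves the metal one atom away from ring B before ring A arrives. The precursors are a single benzene ring, a purchasable boronic acid and a gas. The forward reaction must let CO insertion outrun transmetalation, and must tolerate the acetate and the acetal.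

**9 ⇒ 8 ⇒ 6.** The acetate comes from alcohol 8, and the C1–I bond of 8 comes from benzyl alcohol 6. Electrophilic iodination would not distinguish C1 from C3, since both are ortho to the oxygenated C2 and are activated to a similar degree. Directed lithiation does distinguish them. After deprotonation of the alcohol, C1–H lies between a CH2OLi group and the OMOM group, while C3–H has one director and a methyl neighbour. Using the free alcohol as its alkoxide saves a protection step. The forward reaction is a dilithiation via 7 with iodine quench.

**6 ⇒ 5 ⇒ 4.** Alcohol 6 is the reduction product of ester 5, which is the MOM ether of phenol 4. The acetal is put on before the hydride step so that no acidic phenol is present during the reduction or the later lithiation.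

**4 ⇒ 2.** The C–O bond that becomes the C2 oxygen of ring B is cut back to a C–H bond of methyl 2-methoxy-3-methylbenzoate (2). Of the three ring hydrogens of 2, only the one para to the methoxy group has no ortho substituent. Sterically controlled iridium-catalysed borylation followed by oxidation of boronate 3 therefore places the oxygen exactly there. The neighbouring option is persulfate hydroxylation of acid 1 para to its free phenol. That gives a dihydroxy acid which must then be esterified and its two phenols differentiated, at a cost of two more steps. The borylation gives the differentiated phenol 4 directly.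

**2 ⇒ 1.** Ester 2 is the product of double methylation of 3-methylsalicylic acid (1), a cheap commercial compound that already holds the methyl group, the C5 oxygen and the C6 carbon of ring B in the right order.

## Roads not taken

**Alternative 1:** Ring B itself is opened by cutting C1–C6 and C2–C3, and the C2 oxygen is traced back to a furan oxygen. The precursor is furan–alkyne A2, a 3-methoxy-4-methylfuran whose 2-methylene group is linked through an ether oxygen to a propargylic carbon bearing ring A. In the forward step a monovalent gold catalyst such as (Ph3P)AuNTf2 activates the terminal alkyne. The furan attacks, and rearrangement through an arene oxide gives phenol A1 together with its five-membered cyclic ether.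

- Merits: the substitution pattern of ring B is fixed by the connectivity of A2. The phenol appears unprotected. The crowded benzylic carbon is made at the alcohol level, where an acetylide adds easily to an aryl aldehyde. The step is catalytic and wastes no atoms.
- Weak points: A1 is at the wrong oxidation level. The diaryl-substituted ether carbon must be oxidised to the ketone with ring opening, in the presence of a free hydroquinone monoether. It also competes with a second benzylic ether CH2 that would lead to a lactone. A 3-methoxyfuran is sensitive to acid and air, and its 2-halomethyl or 2-hydroxymethyl derivatives needed to build A2 ionise and polymerise readily. The methoxy group next to the reacting furan carbon slows the gold step. A selective acetylation would still follow.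
- Comparison: this road is better on the steric question, since no bond to a tetra-ortho-substituted carbon is made by coupling. Against that, the chosen plan brings the carbonyl in at the ketone level from CO, makes ring B from a stable benzoate by routine steps, and ends with a single deprotection.

**Alternative 2:** Ring B is cut at C5–C6, C1–C2 and C2–C3. It is traced to the alkenyl(methoxy)carbene complex A4 of zerovalent chromium, one of its CO ligands, and the unsymmetrical alkyne A5. On heating, the alkyne and then CO insert, and the resulting vinylketene cyclises and tautomerises to the 4-methoxyphenol A3. The larger alkyne substituent ends next to the new phenol, which here is the silyloxy(aryl)methyl group, as wanted. The carbene methoxy group becomes the C5 methoxy group, the isopropenyl unit supplies C4 with its methyl group and C3–H, and the acetate is present from the start.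

- Merits: all six ring carbons and all five substituents are set in one step. The route is convergent, and its longest linear sequence could well be shorter than that of the chosen plan.
- Weak points: the chromium is stoichiometric. Regiocontrol rests only on a size difference, and a very bulky alkyne slows insertion. A3 is a free 4-methoxyphenol that is readily oxidised to a quinone while the metal is removed. Desilylation with fluoride next to an acetate invites acyl migration. The final oxidation of the benzhydrol to the ketone must be done beside an unprotected hydroquinone monoether.
- Comparison: in convergence this road is as good or better. The chosen plan sets against it a catalytic metal, a ketone formed directly, no oxidation of an electron-rich phenol, and regiochemistry fixed by C–H borylation and chelation instead of a steric preference.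

**Alternative 3:** The C1–C(=O) bond and the C2–O bond are cut. They are traced to the C1≡C2 aryne of ring B, released by CsF from the ortho-silylaryl triflate A7, and 2,6-dimethoxybenzoic acid A8. The carboxylate adds at C2, and the C1 aryl anion attacks the ester carbonyl through a four-membered intermediate that opens to the ketone and the C2 phenoxide, giving A6.

- Merits: ketone and phenol are set ortho to each other in one metal-free step. The acid partner is cheap and the phenol never needs protection.
- Weak points: two selectivities are not secured. The aryne has only a CH2OMOM group next to C1, a weak inductive and steric bias for addition at C2. The aryl anion must reach a carbonyl shielded by two ortho methoxy groups through a strained transition state, while protonation by a second molecule of acid, giving the aryl ester, is fast. A7 needs the same oxygenated ring B plus a silyl group and a triflate, so it is at least as long to make as iodide 9. A6 is still two steps from the target, one of them acid cleavage of a benzylic MOM ether next to the ketone.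
- Comparison: if it worked, this road would save the phenol protecting group. The chosen plan sets against it that CO insertion moves the reacting centre away from the crowded ring before the second aryl group arrives, and that its regiochemistry is decided by where the iodine sits.

Key step: step 7

## Route

Step 1
Reactants: 1 3-methylsalicylic acid (2-hydroxy-3-methylbenzoic acid)
Product: 2 methyl 2-methoxy-3-methylbenzoate
Conditions: MeI (3 equiv), K2CO3, DMF, 60 °C
Reagents that add atoms: iodomethane CI
Why: Williamson ether synthesis and carboxylate alkylation (SN2) in one operation; warm DMF and excess MeI overcome the hydrogen bond and the ortho methyl group that slow the phenol.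

Step 2
Reactants: 2 methyl 2-methoxy-3-methylbenzoate
Product: 4 methyl 5-hydroxy-2-methoxy-3-methylbenzoate, via the aryl pinacol boronate 3 (not isolated)
Conditions: [Ir(OMe)(cod)]2 (1.5 mol %), 4,4′-di-tert-butyl-2,2′-bipyridine (3 mol %), B2pin2, THF, 80 °C; then KHSO5 (as 2KHSO5·KHSO4·K2SO4), acetone–H2O, rt
Reagents that add atoms: bis(pinacolato)diboron (boryl group of 3) CC1(C)OB(OC1(C)C)B1OC(C)(C)C(C)(C)O1; potassium peroxymonosulfate (oxygen of 4) [K+].OOS(=O)(=O)[O-]
Why: One-pot iridium-catalysed aromatic C–H borylation and oxidation; the borylation is sterically governed and of the three ring hydrogens only the one para to the methoxy group has no ortho substituent, so boron enters there and peroxymonosulfate converts C–B into C–OH at the same carbon without touching the ester.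

Step 3
Reactants: 4 methyl 5-hydroxy-2-methoxy-3-methylbenzoate
Product: 5 methyl 2-methoxy-5-(methoxymethoxy)-3-methylbenzoate
Conditions: MOMCl, i-Pr2NEt, CH2Cl2, 0 °C → rt
Reagents that add atoms: chloromethyl methyl ether COCCl
Why: O-alkylation of an unhindered phenol to its methoxymethyl acetal; the acetal withstands hydride, organolithium and carbonate and later serves as an ortho-directing group.

Step 4
Reactants: 5 methyl 2-methoxy-5-(methoxymethoxy)-3-methylbenzoate
Product: 6 [2-methoxy-5-(methoxymethoxy)-3-methylphenyl]methanol
Conditions: LiAlH4, THF, 0 °C
Reagents that add atoms: none
Why: Hydride reduction of a methyl ester to the primary alcohol; the aryl ethers and the acetal are inert to LiAlH4.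

Step 5
Reactants: 6 [2-methoxy-5-(methoxymethoxy)-3-methylphenyl]methanol
Product: 8 [2-iodo-6-methoxy-3-(methoxymethoxy)-5-methylphenyl]methanol, via the dilithiated benzyl alkoxide 7 (not isolated)
Conditions: n-BuLi (2.3 equiv), TMEDA, Et2O, 0 °C → rt; then I2, THF, −78 °C → rt
Reagents that add atoms: n-butyllithium (lithium of 7) [Li]CCCC; iodine II
Why: Directed ortho-metalation; the first equivalent of base forms the lithium alkoxide and the second removes the one ring hydrogen that lies between the CH2OLi and OMOM groups, as in the known 2-lithiation of 3-alkoxybenzyl alcohols, while the other ring hydrogen has a single director and a methyl neighbour; iodine then traps the aryllithium.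

Step 6
Reactants: 8 [2-iodo-6-methoxy-3-(methoxymethoxy)-5-methylphenyl]methanol
Product: 9 [2-iodo-6-methoxy-3-(methoxymethoxy)-5-methylphenyl]methyl acetate
Conditions: Ac2O, pyridine, DMAP (cat.), CH2Cl2, 0 °C → rt
Reagents that add atoms: acetic anhydride CC(=O)OC(C)=O
Why: Nucleophile-catalysed acylation of the only hydroxyl group; the ester also keeps the benzylic oxygen from closing onto an aroylpalladium intermediate as a lactone in the next step.

Step 7
Reactants: 9 [2-iodo-6-methoxy-3-(methoxymethoxy)-5-methylphenyl]methyl acetate; 10 2,6-dimethoxyphenylboronic acid; 11 carbon monoxide
Product: 12 [2-(2,6-dimethoxybenzoyl)-6-methoxy-3-(methoxymethoxy)-5-methylphenyl]methyl acetate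
Conditions: [1,3-bis(2,6-diisopropylphenyl)imidazol-2-ylidene]PdCl2(3-chloropyridine) (5 mol %), Cs2CO3 (3 equiv), 10 (2 equiv), CO (1–4 atm), chlorobenzene, 80 °C
Reagents that add atoms: 2,6-dimethoxyphenylboronic acid (10) COc1cccc(OC)c1B(O)O; carbon monoxide (11) [C-]#[O+]
Why: Carbonylative Suzuki–Miyaura coupling, known for di-ortho-substituted aryl iodides with N-heterocyclic carbene palladium catalysts; a ketone with four ortho substituents stretches this reaction class but does not leave it. The divalent palladium precatalyst loses 3-chloropyridine and is reduced in the flask to a zerovalent palladium–carbene species, which adds oxidatively to the C1–I bond of 9. Because the arylpalladium iodide is flanked by OMOM and CH2OAc, transmetalation at this stage is slow, whereas the small CO ligand coordinates and inserts to give an aroylpalladium iodide in which the metal sits one atom further from the crowded ring. Carbonate-activated 10 then transfers the 2,6-dimethoxyphenyl group to palladium, and reductive elimination from the acyl(aryl)palladium complex releases 12 and zerovalent palladium. Two aryl–C(=O) bonds form, no ring closes and no stereocentre arises. The step needs chemoselectivity for the ketone over the biaryl, over protodeboronation of 10 and over hydrolysis of the aroylpalladium; the double ortho substitution of 9 and the CO atmosphere secure the first, and anhydrous, sparingly soluble Cs2CO3 in chlorobenzene with an excess of 10 secures the other two. The bulky carbene ligand keeps palladium monoligated, which speeds oxidative addition to the electron-rich iodide and the final reductive elimination. The acetate and the acetal are inert to anhydrous carbonate, and since both oxygens are masked neither can capture the aroylpalladium as lactone or ester.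

Step 8
Reactants: 12 [2-(2,6-dimethoxybenzoyl)-6-methoxy-3-(methoxymethoxy)-5-methylphenyl]methyl acetate
Product: 13 preacredinone A, [2-(2,6-dimethoxybenzoyl)-3-hydroxy-6-methoxy-5-methylphenyl]methyl acetate
Conditions: TFA, CH2Cl2, 0 °C → rt; aq. NaHCO3 work-up
Reagents that add atoms: none
Why: Acid-catalysed cleavage of an aryl methoxymethyl acetal, made easy by the ortho carbonyl group that hydrogen-bonds the liberated phenol; a primary acetate is stable to anhydrous TFA at this temperature.

## Compound list

1 | 3-methylsalicylic acid (2-hydroxy-3-methylbenzoic acid) | Cc1cccc(C(=O)O)c1O | starting material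
2 | methyl 2-methoxy-3-methylbenzoate | COC(=O)c1cccc(C)c1OC | intermediate
3 | methyl 2-methoxy-3-methyl-5-(4,4,5,5-tetramethyl-1,3,2-dioxaborolan-2-yl)benzoate | COC(=O)c1cc(B2OC(C)(C)C(C)(C)O2)cc(C)c1OC | intermediate (not isolated)
4 | methyl 5-hydroxy-2-methoxy-3-methylbenzoate | COC(=O)c1cc(O)cc(C)c1OC | intermediate
5 | methyl 2-methoxy-5-(methoxymethoxy)-3-methylbenzoate | COCOc1cc(C)c(OC)c(C(=O)OC)c1 | intermediate
6 | [2-methoxy-5-(methoxymethoxy)-3-methylphenyl]methanol | COCOc1cc(C)c(OC)c(CO)c1 | intermediate
7 | lithium [2-lithio-6-methoxy-3-(methoxymethoxy)-5-methylphenyl]methanolate | [Li]OCc1c([Li])c(OCOC)cc(C)c1OC | intermediate (not isolated)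
8 | [2-iodo-6-methoxy-3-(methoxymethoxy)-5-methylphenyl]methanol | OCc1c(I)c(OCOC)cc(C)c1OC | intermediate
9 | [2-iodo-6-methoxy-3-(methoxymethoxy)-5-methylphenyl]methyl acetate | CC(=O)OCc1c(I)c(OCOC)cc(C)c1OC | intermediate
10 | 2,6-dimethoxyphenylboronic acid | COc1cccc(OC)c1B(O)O | starting material
11 | carbon monoxide | [C-]#[O+] | starting material
12 | [2-(2,6-dimethoxybenzoyl)-6-methoxy-3-(methoxymethoxy)-5-methylphenyl]methyl acetate | CC(=O)OCc1c(C(=O)c2c(OC)cccc2OC)c(OCOC)cc(C)c1OC | intermediate
13 | preacredinone A, [2-(2,6-dimethoxybenzoyl)-3-hydroxy-6-methoxy-5-methylphenyl]methyl acetate | COc1cccc(OC)c1C(=O)c1c(O)cc(C)c(OC)c1COC(C)=O | target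

## Step count and risks

Total step count: 8. Longest linear sequence: 8 steps (1 → 13). Compounds 10 and 11 are used as bought.

**Step 7 (key step).** The most likely failure is slow transfer of the di-ortho-substituted aryl group from boron to the aroylpalladium. Protodeboronation of the electron-rich boronic acid, and hydrolysis or reduction of the aroylpalladium, then outrun ketone formation. Partial cleavage of the acetate by carbonate and adventitious water is a lesser concern. The fallback forms the same C1–carbonyl bond at the carbinol level, where additions of di-ortho-substituted aryllithiums to aldehydes are reliable. It sets out from 6. Dilithiation as in step 5 gives 7, which is quenched with 2,6-dimethoxybenzaldehyde instead of iodine to give racemic (2,6-dimethoxyphenyl)[2-(hydroxymethyl)-3-methoxy-6-(methoxymethoxy)-4-methylphenyl]methanol F1. The primary alcohol is acetylated selectively over the buried secondary carbinol (Ac2O, pyridine, 0 °C) to give racemic [2-[(2,6-dimethoxyphenyl)(hydroxy)methyl]-6-methoxy-3-(methoxymethoxy)-5-methylphenyl]methyl acetate F2. Oxidation with Dess–Martin periodinane then gives the ketone, and the fallback returns to the route at 12.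

**Step 5.** Metalation may be incomplete or misdirected. The dilithio alkoxide aggregates and dissolves poorly, and deprotonation next to the methyl group or at the aryl methyl group could compete. The fallback changes the directing group. It sets out from 6, which MnO2 oxidises to 2-methoxy-5-(methoxymethoxy)-3-methylbenzaldehyde F3. Addition of LiN(CH3)CH2CH2N(CH3)2 protects the aldehyde in the flask as the lithium α-amino alkoxide F4 (lithium {[2-(dimethylamino)ethyl](methyl)amino}[2-methoxy-5-(methoxymethoxy)-3-methylphenyl]methanolate). Its chelating diamine arm, together with the OMOM group, directs n-BuLi to the same ring carbon to give the ring-lithiated α-amino alkoxide F5. Iodine quench and aqueous work-up release 2-iodo-6-methoxy-3-(methoxymethoxy)-5-methylbenzaldehyde F6, and NaBH4 reduction returns to the route at 8.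

**Step 8.** Two processes threaten this step. One is acid-induced ionisation of the ortho-methoxybenzylic C–O bond with loss of the acetate. The other is alkylation of the freed phenol ring at C3 by the methoxymethyl cation. The fallback puts the ester on last, so that acid never meets the acetate. It sets out from 12. K2CO3 in methanol removes the acetate to give (2,6-dimethoxyphenyl)[2-(hydroxymethyl)-3-methoxy-6-(methoxymethoxy)-4-methylphenyl]methanone F7. Dilute aqueous HCl in THF at rt, where water traps the acetal fragment and returns any hemiketal to the open ketone, gives (2,6-dimethoxyphenyl)[6-hydroxy-2-(hydroxymethyl)-3-methoxy-4-methylphenyl]methanone F8. The primary alcohol is then acetylated with acetyl chloride and 2,4,6-collidine at −78 °C, the phenol being hindered and held in a hydrogen bond to the ketone. The fallback returns at 13.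

**Step 2.** The one-pot sequence may suffer from incomplete borylation of a ring deactivated towards C–H activation by crowding. The electron-rich phenol may also be oxidised further towards a quinone by peroxymonosulfate. The fallback is the classical para-hydroxylation and sets out from 1. Elbs persulfate oxidation (K2S2O8, aqueous NaOH, then hot dilute HCl) gives, through the aryl sulfate potassium 3-carboxy-4-hydroxy-5-methylphenyl sulfate F9, 2,5-dihydroxy-3-methylbenzoic acid F10. Fischer esterification (MeOH, H2SO4) gives methyl 2,5-dihydroxy-3-methylbenzoate F11. MOMCl and i-Pr2NEt protect the phenol that is not hydrogen-bonded to the ester, giving methyl 2-hydroxy-5-(methoxymethoxy)-3-methylbenzoate F12. Methylation with MeI and K2CO3 in DMF returns to the route at 5.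

## Further compounds

F1 | step 7 | rac-(2,6-dimethoxyphenyl)[2-(hydroxymethyl)-3-methoxy-6-(methoxymethoxy)-4-methylphenyl]methanol | OCc1c(C(O)c2c(OC)cccc2OC)c(OCOC)cc(C)c1OC
F2 | step 7 | rac-[2-[(2,6-dimethoxyphenyl)(hydroxy)methyl]-6-methoxy-3-(methoxymethoxy)-5-methylphenyl]methyl acetate | CC(=O)OCc1c(C(O)c2c(OC)cccc2OC)c(OCOC)cc(C)c1OC
F3 | step 5 | 2-methoxy-5-(methoxymethoxy)-3-methylbenzaldehyde | O=Cc1cc(OCOC)cc(C)c1OC
F4 | step 5 | rac-lithium {[2-(dimethylamino)ethyl](methyl)amino}[2-methoxy-5-(methoxymethoxy)-3-methylphenyl]methanolate | [Li]OC(N(C)CCN(C)C)c1cc(OCOC)cc(C)c1OC
F5 | step 5 | rac-lithium {[2-(dimethylamino)ethyl](methyl)amino}[2-lithio-6-methoxy-3-(methoxymethoxy)-5-methylphenyl]methanolate | [Li]OC(N(C)CCN(C)C)c1c([Li])c(OCOC)cc(C)c1OC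
F6 | step 5 | 2-iodo-6-methoxy-3-(methoxymethoxy)-5-methylbenzaldehyde | O=Cc1c(I)c(OCOC)cc(C)c1OC
F7 | step 8 | (2,6-dimethoxyphenyl)[2-(hydroxymethyl)-3-methoxy-6-(methoxymethoxy)-4-methylphenyl]methanone | OCc1c(C(=O)c2c(OC)cccc2OC)c(OCOC)cc(C)c1OC
F8 | step 8 | (2,6-dimethoxyphenyl)[6-hydroxy-2-(hydroxymethyl)-3-methoxy-4-methylphenyl]methanone | OCc1c(C(=O)c2c(OC)cccc2OC)c(O)cc(C)c1OC
F9 | step 2 | potassium 3-carboxy-4-hydroxy-5-methylphenyl sulfate | Cc1cc(OS(=O)(=O)[O-])cc(C(=O)O)c1O.[K+]
F10 | step 2 | 2,5-dihydroxy-3-methylbenzoic acid | Cc1cc(O)cc(C(=O)O)c1O
F11 | step 2 | methyl 2,5-dihydroxy-3-methylbenzoate | COC(=O)c1cc(O)cc(C)c1O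
F12 | step 2 | methyl 2-hydroxy-5-(methoxymethoxy)-3-methylbenzoate | COCOc1cc(C)c(O)c(C(=O)OC)c1
A1 | alternative 1 | rac-3-(2,6-dimethoxyphenyl)-7-methoxy-6-methyl-1,3-dihydro-2-benzofuran-4-ol | COc1cccc(OC)c1C1OCc2c(OC)c(C)cc(O)c12
A2 | alternative 1 | rac-2-({[1-(2,6-dimethoxyphenyl)prop-2-yn-1-yl]oxy}methyl)-3-methoxy-4-methylfuran | C#CC(OCc1occ(C)c1OC)c1c(OC)cccc1OC
A3 | alternative 2 | rac-2-{[(tert-butyldimethylsilyl)oxy](2,6-dimethoxyphenyl)methyl}-3-hydroxy-6-methoxy-5-methylbenzyl acetate | COc1cccc(OC)c1C(O[Si](C)(C)C(C)(C)C)c1c(O)cc(C)c(OC)c1COC(C)=O
A4 | alternative 2 | pentacarbonyl[methoxy(prop-1-en-2-yl)methylidene]chromium | COC(C(C)=C)=[Cr](=C=O)(=C=O)(=C=O)(=C=O)=C=O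
A5 | alternative 2 | rac-4-[(tert-butyldimethylsilyl)oxy]-4-(2,6-dimethoxyphenyl)but-2-yn-1-yl acetate | CC(=O)OCC#CC(O[Si](C)(C)C(C)(C)C)c1c(OC)cccc1OC
A6 | alternative 3 | (2,6-dimethoxyphenyl){2-hydroxy-5-methoxy-6-[(methoxymethoxy)methyl]-4-methylphenyl}methanone | COCOCc1c(C(=O)c2c(OC)cccc2OC)c(O)cc(C)c1OC
A7 | alternative 3 | 4-methoxy-3-[(methoxymethoxy)methyl]-5-methyl-2-(trimethylsilyl)phenyl trifluoromethanesulfonate | COCOCc1c([Si](C)(C)C)c(OS(=O)(=O)C(F)(F)F)cc(C)c1OC
A8 | alternative 3 | 2,6-dimethoxybenzoic acid | COc1cccc(OC)c1C(=O)O
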